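Everything rests on cutting the C2'–C3' bond of the cyclopentane ring. C2' is a quaternary carbon that bears a carbonyl carbon and sits beside quaternary C1'. That pattern is the footprint of a 1,2-shift in the epoxide of a 1,6,6-trisubstituted cyclohexene. In one operation a bulky aluminium Lewis acid contracts the six-membered ring to the cyclopentane, builds quaternary C2' with inversion and releases its formyl group. The precursor is a silyl-protected hydroxyethyl cyclohexene oxide whose oxygen lies cis to the C1' arm. Its founding stereocentre comes from catalytic asymmetric allylation. Chromene C2 is set later, independently, by enantioselective sulfenoetherification of an (E)-trisubstituted alkene.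

Key step: step 8

Assumption: C1'–C5' number the cyclopentane (C1' carries the chain to the chromene, C2' the enone) and O1–C8a the chromene; the carbinol centres made in steps 9 and 13 are carried as epimer mixtures because step 22 erases them; the (R)-antipode of the selenophosphoramide in step 20 is assumed to sulfenylate the required alkene face, and the (S)-antipode is used if the sense proves opposite.

Step 1
Reactants: 1 2-methylcyclohexanone (racemic); 2 allyl chloroformate
Product: 4 allyl 2-methylcyclohex-1-en-1-yl carbonate, via potassium enolate 3 (not isolated)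
Conditions: KOt-Bu, DMF, rt; then 2, 0 °C
Reagents that add atoms: none
Why: Equilibrating deprotonation in a polar aprotic solvent favours the more substituted potassium enolate, which the hard chloroformate acylates on oxygen (enol carbonate formation), and the stereocentre of racemic 1 disappears in the planar enol.

Step 2
Reactants: 4 allyl 2-methylcyclohex-1-en-1-yl carbonate
Product: 5 (S)-2-allyl-2-methylcyclohexanone
Conditions: Pd2(dba)3 (2.5 mol %), (S)-t-Bu-PHOX [(S)-4-tert-butyl-2-(2-diphenylphosphinophenyl)oxazoline, 6 mol %], THF, 25 °C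
Reagents that add atoms: none
Why: Decarboxylative asymmetric allylic alkylation (Tsuji–Trost type): zerovalent palladium ionises the allyl carbonate, CO2 is lost, and the allylpalladium enolate recombines at the fully substituted carbon inside the chiral P,N-ligand pocket, the (S)-ligand setting the future C1' as (S), while the small share of the other enantiomer is removed after step 22 as a diastereomer once the second catalyst-controlled centre is present.

Step 3
Reactants: 5 (S)-2-allyl-2-methylcyclohexanone
Product: 7 (S)-6-allyl-6-methylcyclohex-1-en-1-yl trifluoromethanesulfonate, via lithium enolate 6 (not isolated)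
Conditions: LiN(i-Pr)2, THF, −78 °C; then PhNTf2, −78 °C → rt
Reagents that add atoms: N-phenylbis(trifluoromethanesulfonimide), O=S(=O)(N(c1ccccc1)S(=O)(=O)C(F)(F)F)C(F)(F)F
Why: Only one α-carbon carries hydrogen, so deprotonation and O-sulfonylation (enol triflate formation) give a single regioisomer and leave the quaternary centre untouched.

Step 4
Reactants: 7 (S)-6-allyl-6-methylcyclohex-1-en-1-yl trifluoromethanesulfonate
Product: 9 (S)-6-(2-hydroxyethyl)-6-methylcyclohex-1-en-1-yl trifluoromethanesulfonate, via ozonide 8 (not isolated)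
Conditions: O3 (one equivalent, dye end point), CH2Cl2, −78 °C; then NaBH4, MeOH, −78 → 0 °C
Reagents that add atoms: ozone, [O-][O+]=O
Why: Electrophilic ozone attacks the monosubstituted allyl alkene far faster than the triflate-deactivated ring alkene, and borohydride reduces the ozonide to the primary alcohol (reductive ozonolysis) without touching the enol triflate or the stereocentre.

Step 5
Reactants: 9 (S)-6-(2-hydroxyethyl)-6-methylcyclohex-1-en-1-yl trifluoromethanesulfonate
Product: 10 2-[(1S)-1,2-dimethylcyclohex-2-en-1-yl]ethanol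
Conditions: MeMgBr (3 equiv), Fe(acac)3 (10 mol %), THF/NMP, −20 → 0 °C
Reagents that add atoms: methylmagnesium bromide, C[Mg]Br
Why: Iron-catalysed Kumada-type cross-coupling of alkenyl triflates accepts hindered partners and a magnesium alkoxide (made by the first equivalent of Grignard reagent), so methyl replaces triflate with the ring alkene fixed in position and no protecting group is needed.

Step 6
Reactants: 10 2-[(1S)-1,2-dimethylcyclohex-2-en-1-yl]ethanol
Product: 11 2-[(1R,2S,6S)-1,2-dimethyl-7-oxabicyclo[4.1.0]heptan-2-yl]ethanol (epoxide oxygen cis to the hydroxyethyl arm)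
Conditions: VO(acac)2 (5 mol %), t-BuOOH (decane), toluene, 0 °C → rt
Reagents that add atoms: tert-butyl hydroperoxide, CC(C)(C)OO
Why: Hydroxyl-directed vanadium-catalysed epoxidation: the arm alcohol binds the vanadium tert-butylperoxo complex and, tethered to C1', reaches only its own face of the trisubstituted alkene while undirected oxidation by this system is slow, so both epoxide carbons are set with oxygen cis to the arm, and rear-side attack of the arm hydroxyl on this cis epoxide is geometrically impossible.

Step 7
Reactants: 11 epoxy alcohol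
Product: 12 tert-butyl{2-[(1R,2S,6S)-1,2-dimethyl-7-oxabicyclo[4.1.0]heptan-2-yl]ethoxy}dimethylsilane (epoxide oxygen cis to the silyloxyethyl arm)
Conditions: TBSCl, imidazole, CH2Cl2, 0 °C → rt
Reagents that add atoms: tert-butyldimethylsilyl chloride, CC(C)(C)[Si](C)(C)Cl
Why: Silylation of a primary alcohol under mild base leaves the acid-sensitive epoxide and all three stereocentres intact and masks the arm oxygen for the Lewis acid step.

Step 8
Reactants: 12 silyl-protected cis epoxide
Product: 13 (1S,2S)-2-[2-(tert-butyldimethylsilyloxy)ethyl]-1,2-dimethylcyclopentane-1-carbaldehyde (methyl groups cis, formyl cis to the arm)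
Conditions: MeAl(OAr)2 (Ar = 4-bromo-2,6-di-tert-butylphenyl; 1.5 equiv, made from AlMe3 and ArOH), CH2Cl2, −78 °C
Reagents that add atoms: none
Why: The oxophilic aluminium centre binds the epoxide oxygen and stretches its bond to the tertiary carbon (future C2'), and as positive charge builds there the ring methylene on the neighbouring CH–O carbon (future C3') moves to the rear of the departing oxygen while that CH–O carbon collapses to the formyl group (Meinwald rearrangement, a semipinacol-type 1,2-alkyl shift known for trisubstituted cyclohexene oxides). The cyclopentane is closed by this suprafacial 1,2-shift, a six-to-five ring contraction that makes C2'–C3' and breaks the bond from C3' to the carbinol carbon, not by an exo or endo cyclisation. C2' is the only new stereocentre and is set stereospecifically, because migration anti to the C–O bond inverts it, so oxygen cis to the C1' arm ends as a formyl group cis to that arm with the two methyl groups cis, and C1' is untouched. The step needs ring-carbon migration to beat hydride shift (which would give the cyclohexanone), shifts from C1' and capture by the arm oxygen. The very bulky bis(aryloxide) penalises the hydride-shift geometry, which presses the aluminoxy group against the C2' methyl and the C1' substituents, whereas the ring-carbon shift swings it out of the ring; only migration from the oxygen-bearing carbon is paid for by carbonyl formation; and the arm lies on the face of the leaving oxygen with its own oxygen under a bulky silyl group, so it cannot attack from the rear at −78 °C.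

Step 9
Reactants: 13 aldehyde; 14 2-methylbut-3-yn-2-ol
Product: 16 1-{(1S,2S)-2-[2-(tert-butyldimethylsilyloxy)ethyl]-1,2-dimethylcyclopentyl}-4-methylpent-2-yne-1,4-diol (C1 epimers), via dilithio alkynolate 15 (not isolated)
Conditions: 14, n-BuLi (2 equiv per alkynol), THF, −78 → 0 °C; then 13, −78 °C → rt
Reagents that add atoms: none
Why: 1,2-Addition of a lithium acetylide to a non-enolisable aldehyde works because the slim linear nucleophile copes with the neopentyl surroundings, and the new carbinol centre forms without control but is erased in step 22.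

Step 10
Reactants: 16 propargylic diol
Product: 17 tris(tert-butyldimethylsilyl) ether of 16 (primary, secondary propargylic and tertiary oxygen all silylated)
Conditions: TBSOTf (3 equiv), 2,6-lutidine, CH2Cl2, 0 °C → rt
Reagents that add atoms: tert-butyldimethylsilyl trifluoromethanesulfonate, CC(C)(C)[Si](C)(C)OS(=O)(=O)C(F)(F)F
Why: A silyl triflate with a hindered pyridine base silylates even hindered secondary and tertiary propargylic alcohols, which shields them from the organometallic steps that follow.

Step 11
Reactants: 17 tris(silyl) ether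
Product: 18 2-{(1S,2S)-2-[1,4-bis(tert-butyldimethylsilyloxy)-4-methylpent-2-yn-1-yl]-1,2-dimethylcyclopentyl}ethanol
Conditions: camphorsulfonic acid (10 mol %), MeOH/CH2Cl2, 0 °C
Reagents that add atoms: none
Why: Acid-catalysed methanolysis of silyl ethers is governed by steric access, so the open primary ether is cleaved well before the neopentyl-type secondary and the tertiary ones (selective desilylation).

Step 12
Reactants: 18 primary alcohol
Product: 19 {(1S,2S)-2-[1,4-bis(tert-butyldimethylsilyloxy)-4-methylpent-2-yn-1-yl]-1,2-dimethylcyclopentyl}acetaldehyde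
Conditions: Dess–Martin periodinane, CH2Cl2, 0 °C → rt
Reagents that add atoms: none
Why: Dess–Martin oxidation stops cleanly at the aldehyde under nearly neutral conditions that silyl ethers and the alkyne tolerate.

Step 13
Reactants: 19 aldehyde; 20 propargyl bromide
Product: 22 1-{(1S,2S)-2-[1,4-bis(tert-butyldimethylsilyloxy)-4-methylpent-2-yn-1-yl]-1,2-dimethylcyclopentyl}pent-4-yn-2-ol (carbinol epimers), via allenylzinc bromide 21 (not isolated)
Conditions: Zn dust, THF, 0 °C → rt
Reagents that add atoms: none
Why: Barbier-type propargylation, in which the allenylzinc species reacts through its remote carbon (SE2') to give the homopropargylic alcohol, brings in chromene C3, C2 and the CH2 beside C2, and the uncontrolled carbinol centre is erased in step 22.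

Step 14
Reactants: 23 4-methoxy-2-methylphenol
Product: 24 2-hydroxy-5-methoxy-3-methylbenzaldehyde
Conditions: MgCl2, Et3N, paraformaldehyde, MeCN, reflux
Reagents that add atoms: formaldehyde (as paraformaldehyde), C=O
Why: Magnesium-mediated ortho-formylation (Casnati–Skattebøl reaction) delivers formaldehyde from the magnesium phenoxide to the only free ortho position, and a second formaldehyde takes up hydride to give the aldehyde.

Step 15
Reactants: 24 salicylaldehyde
Product: 25 2-(tert-butyldimethylsilyloxy)-5-methoxy-3-methylbenzaldehyde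
Conditions: TBSCl, imidazole, DMAP (cat.), DMF, rt
Reagents that add atoms: tert-butyldimethylsilyl chloride, CC(C)(C)[Si](C)(C)Cl
Why: Phenol silylation in DMF overcomes the hydrogen bond to the formyl group and installs a group that fluoride removes together with the other silyl ethers in step 19.

Step 16
Reactants: 25 silyloxy aldehyde
Product: 26 [2-(tert-butyldimethylsilyloxy)-5-methoxy-3-methylphenyl]methanol
Conditions: NaBH4, THF/EtOH, 0 °C, short reaction time
Reagents that add atoms: none
Why: Borohydride reduction of an aryl aldehyde is fast at 0 °C, and a prompt mildly acidic quench leaves no time for silyl migration from the phenol oxygen to the benzylic alkoxide.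

Step 17
Reactants: 26 benzylic alcohol
Product: 27 [2-(bromomethyl)-4-methoxy-6-methylphenoxy](tert-butyl)dimethylsilane
Conditions: CBr4, PPh3, CH2Cl2, 0 °C
Reagents that add atoms: carbon tetrabromide, BrC(Br)(Br)Br
Why: The Appel reaction converts the benzylic alcohol into the bromide under neutral conditions that keep the aryl silyl ether in place.

Step 18
Reactants: 22 homopropargylic alcohol; 27 benzylic bromide
Product: 29 (E)-configured union product, in which ArCH2–CH=C(CH3)–CH2–CH(OH)–CH2– is attached to C1' (Ar = 2-silyloxy-5-methoxy-3-methylphenyl; propargylic silyl ethers retained), via alkenylalane 28 (not isolated)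
Conditions: AlMe3 (4 equiv), Cp2ZrCl2 (0.3 equiv), CH2Cl2, 0 °C → rt; excess AlMe3 evaporated; then 27, Pd(PPh3)4 (5 mol %), THF, rt
Reagents that add atoms: trimethylaluminium, C[Al](C)C
Why: Negishi zirconium-catalysed carboalumination adds methyl and aluminium syn across the terminal alkyne with methyl on the inner carbon (the flanked internal alkyne stays inert and the alcohol reacts on as its aluminium alkoxide), and palladium-catalysed alkenyl–benzyl cross-coupling proceeds with retention, which fixes the (E)-trisubstituted alkene.

Step 19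
Reactants: 29 union product
Product: 30 tetraol (free phenol, free chain carbinol, free secondary and tertiary propargylic alcohols; (E)-alkene unchanged)
Conditions: Bu4NF (6 equiv), THF, rt → 45 °C
Reagents that add atoms: none
Why: Fluoride-driven Si–O cleavage removes the aryl, secondary and tertiary silyl groups in one operation, and nothing base-sensitive is present because both ketones are still alcohols.

Step 20
Reactants: 30 tetraol
Product: 31 (2R,3S)-6-methoxy-2,8-dimethyl-3-(phenylsulfanyl)chroman carrying at C2 the CH2–CH(OH)–CH2– chain to C1'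
Conditions: N-(phenylthio)phthalimide (1.1 equiv), (R)-BINAM-derived N,N'-dimethyl(diisopropylamino)selenophosphoramide (10 mol %), MsOH (0.25 equiv), CH2Cl2, −20 °C
Reagents that add atoms: N-(phenylthio)phthalimide, O=C1c2ccccc2C(=O)N1Sc1ccccc1
Why: Lewis-base-catalysed enantioselective sulfenoetherification transfers PhS+ from the chiral selenophosphoramide to the C2-Si/C3-Si face of the alkene to give a configurationally stable thiiranium ion, which the phenol opens anti at the tertiary carbon (Markovnikov, 6-endo), so catalyst face selection together with the (E)-geometry sets C2 as (R) and C3 as (S) independently of the remote cyclopentane, while no aliphatic hydroxyl can reach C2 through a viable ring.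

Step 21
Reactants: 31 3-(phenylsulfanyl)chroman
Product: 33 (2R)-2H-chromene triol (C3=C4 alkene; chain carbinol and both propargylic alcohols free), via sulfoxide 32 (not isolated)
Conditions: mCPBA (1.0 equiv), CH2Cl2, −78 °C; then toluene, 90 °C
Reagents that add atoms: none
Why: Chemoselective sulfide oxidation followed by thermal sulfoxide syn-elimination can only take a benzylic C4 hydrogen because C2 has none, so the C3=C4 alkene forms regiospecifically, the C3 centre is removed and C2 is not involved.

Step 22
Reactants: 33 chromene triol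
Product: 34 ynone diketone, (2R)-chromene with CH2–C(=O)–CH2– to C1' and C(=O)–C≡C–C(CH3)2OH on C2'
Conditions: Dess–Martin periodinane (3 equiv), CH2Cl2, 0 °C → rt
Reagents that add atoms: none
Why: Dess–Martin oxidation takes both secondary carbinols to carbonyl groups so that all epimers converge on one compound, cannot touch the tertiary alcohol, and is free of base, which matters because the new β-aryloxy ketone could otherwise expel the phenoxide (E1cB) and scramble C2.

Step 23
Reactants: 34 ynone diketone
Product: 35 target CNP0137762.2, (2R,1'S,2'S), (Z)-enone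
Conditions: H2 (1 atm), Pd/CaCO3 poisoned with Pb(OAc)2, quinoline, EtOAc, 0 °C → rt, stopped after one equivalent of H2
Reagents that add atoms: none
Why: Semihydrogenation over lead-poisoned palladium (Lindlar type) adds hydrogen syn to the alkyne and gives the (Z)-enone, while the cis-disubstituted chromene alkene and the ketones are not reduced on the poisoned surface and no stereocentre is touched.

Compound list
1 | 2-methylcyclohexanone (racemic) | CC1CCCCC1=O | starting material
2 | allyl chloroformate | C=CCOC(=O)Cl | starting material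
3 | potassium 2-methylcyclohex-1-en-1-olate | CC1=C([O-])CCCC1.[K+] | intermediate
4 | allyl 2-methylcyclohex-1-en-1-yl carbonate | C=CCOC(=O)OC1=C(C)CCCC1 | intermediate
5 | (S)-2-allyl-2-methylcyclohexanone | C=CC[C@]1(C)CCCCC1=O | intermediate
6 | lithium (S)-6-allyl-6-methylcyclohex-1-en-1-olate | C=CC[C@]1(C)CCCC=C1[O-].[Li+] | intermediate
7 | (S)-6-allyl-6-methylcyclohex-1-en-1-yl trifluoromethanesulfonate | C=CC[C@]1(C)CCCC=C1OS(=O)(=O)C(F)(F)F | intermediate
8 | 1,2,4-trioxolane (ozonide) of the allyl alkene of 7 | C1OOC(C[C@]2(C)CCCC=C2OS(=O)(=O)C(F)(F)F)O1 | intermediate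
9 | (S)-6-(2-hydroxyethyl)-6-methylcyclohex-1-en-1-yl trifluoromethanesulfonate | OCC[C@]1(C)CCCC=C1OS(=O)(=O)C(F)(F)F | intermediate
10 | 2-[(1S)-1,2-dimethylcyclohex-2-en-1-yl]ethanol | OCC[C@]1(C)CCCC=C1C | intermediate
11 | 2-[(1R,2S,6S)-1,2-dimethyl-7-oxabicyclo[4.1.0]heptan-2-yl]ethanol, oxygen cis to the arm | OCC[C@]1(C)CCC[C@@H]2O[C@]12C | intermediate
12 | tert-butyldimethylsilyl ether of 11 (key-step precursor) | CC(C)(C)[Si](C)(C)OCC[C@]1(C)CCC[C@@H]2O[C@]12C | intermediate
13 | (1S,2S)-2-[2-(tert-butyldimethylsilyloxy)ethyl]-1,2-dimethylcyclopentane-1-carbaldehyde (key-step product) | CC(C)(C)[Si](C)(C)OCC[C@]1(C)CCC[C@]1(C)C=O | intermediate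
14 | 2-methylbut-3-yn-2-ol | C#CC(C)(C)O | starting material
15 | dilithium salt of 2-methylbut-3-yn-2-ol (C- and O-lithiated) | [Li]C#CC(C)(C)O[Li] | intermediate
16 | 1-{(1S,2S)-2-[2-(tert-butyldimethylsilyloxy)ethyl]-1,2-dimethylcyclopentyl}-4-methylpent-2-yne-1,4-diol (C1 epimers) | CC(C)(C)[Si](C)(C)OCC[C@]1(C)CCC[C@]1(C)C(O)C#CC(C)(C)O | intermediate
17 | tris(tert-butyldimethylsilyl) ether of 16 | CC(C)(C)[Si](C)(C)OCC[C@]1(C)CCC[C@]1(C)C(O[Si](C)(C)C(C)(C)C)C#CC(C)(C)O[Si](C)(C)C(C)(C)C | intermediate
18 | 2-{(1S,2S)-2-[1,4-bis(tert-butyldimethylsilyloxy)-4-methylpent-2-yn-1-yl]-1,2-dimethylcyclopentyl}ethanol | OCC[C@]1(C)CCC[C@]1(C)C(O[Si](C)(C)C(C)(C)C)C#CC(C)(C)O[Si](C)(C)C(C)(C)C | intermediate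
19 | {(1S,2S)-2-[1,4-bis(tert-butyldimethylsilyloxy)-4-methylpent-2-yn-1-yl]-1,2-dimethylcyclopentyl}acetaldehyde | O=CC[C@]1(C)CCC[C@]1(C)C(O[Si](C)(C)C(C)(C)C)C#CC(C)(C)O[Si](C)(C)C(C)(C)C | intermediate
20 | propargyl bromide | C#CCBr | starting material
21 | allenylzinc bromide | C=C=C[Zn]Br | intermediate
22 | 1-{(1S,2S)-2-[1,4-bis(tert-butyldimethylsilyloxy)-4-methylpent-2-yn-1-yl]-1,2-dimethylcyclopentyl}pent-4-yn-2-ol (epimers) | C#CCC(O)C[C@]1(C)CCC[C@]1(C)C(O[Si](C)(C)C(C)(C)C)C#CC(C)(C)O[Si](C)(C)C(C)(C)C | intermediate
23 | 4-methoxy-2-methylphenol | COc1ccc(O)c(C)c1 | starting material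
24 | 2-hydroxy-5-methoxy-3-methylbenzaldehyde | COc1cc(C)c(O)c(C=O)c1 | intermediate
25 | 2-(tert-butyldimethylsilyloxy)-5-methoxy-3-methylbenzaldehyde | COc1cc(C)c(O[Si](C)(C)C(C)(C)C)c(C=O)c1 | intermediate
26 | [2-(tert-butyldimethylsilyloxy)-5-methoxy-3-methylphenyl]methanol | COc1cc(C)c(O[Si](C)(C)C(C)(C)C)c(CO)c1 | intermediate
27 | [2-(bromomethyl)-4-methoxy-6-methylphenoxy](tert-butyl)dimethylsilane | COc1cc(C)c(O[Si](C)(C)C(C)(C)C)c(CBr)c1 | intermediate
28 | (E)-2-methylalk-1-enyl(dimethyl)alane from 22, carbinol as its dimethylaluminium alkoxide | C[Al](C)/C=C(\C)CC(O[Al](C)C)C[C@]1(C)CCC[C@]1(C)C(O[Si](C)(C)C(C)(C)C)C#CC(C)(C)O[Si](C)(C)C(C)(C)C | intermediate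
29 | (E)-alkene union product, aryl and both propargylic oxygens silylated, chain carbinol free | COc1cc(C)c(O[Si](C)(C)C(C)(C)C)c(C/C=C(\C)CC(O)C[C@]2(C)CCC[C@]2(C)C(O[Si](C)(C)C(C)(C)C)C#CC(C)(C)O[Si](C)(C)C(C)(C)C)c1 | intermediate
30 | tetraol (free phenol, three free alcohols, (E)-alkene) | COc1cc(C)c(O)c(C/C=C(\C)CC(O)C[C@]2(C)CCC[C@]2(C)C(O)C#CC(C)(C)O)c1 | intermediate
31 | (2R,3S)-3-(phenylsulfanyl)chroman triol | COc1cc(C)c2c(c1)C[C@H](Sc1ccccc1)[C@@](C)(CC(O)C[C@]1(C)CCC[C@]1(C)C(O)C#CC(C)(C)O)O2 | intermediate
32 | sulfoxide of 31 (sulfur epimers) | COc1cc(C)c2c(c1)C[C@H](S(=O)c1ccccc1)[C@@](C)(CC(O)C[C@]1(C)CCC[C@]1(C)C(O)C#CC(C)(C)O)O2 | intermediate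
33 | (2R)-2H-chromene triol | COc1cc(C)c2c(c1)C=C[C@@](C)(CC(O)C[C@]1(C)CCC[C@]1(C)C(O)C#CC(C)(C)O)O2 | intermediate
34 | (2R,1'S,2'S)-ynone diketone | COc1cc(C)c2c(c1)C=C[C@@](C)(CC(=O)C[C@]1(C)CCC[C@]1(C)C(=O)C#CC(C)(C)O)O2 | intermediate
35 | CNP0137762.2, (2R,1'S,2'S), (Z)-enone | COc1cc(C)c2c(c1)C=C[C@@](C)(CC(=O)C[C@]1(C)CCC[C@]1(C)C(=O)/C=C\C(C)(C)O)O2 | target

Total step count: 23. Longest linear sequence: 19 steps (steps 1–13 and 18–23). Steps 14–17 form the four-step aryl branch.

Steps most likely to fail

Step 8. Hydride shift may outrun ring-carbon migration, or the developing cation may be captured by the arm oxygen, because the migration terminus is flanked by a quaternary carbon. The fallback sets out from 5 and returns at 13, and it builds C2' by ring contraction first and alkylation second.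
- LiN(SiMe3)2 and CF3CO2CH2CF3 give the trifluoroacetyl ketone F1.
- MsN3 and Et3N transfer the diazo group to give the diazoketone F2.
- Photochemical Wolff rearrangement in MeOH contracts the ring to the cyclopentane ester F3.
- LiN(i-Pr)2 and MeI methylate the ester enolate on the face away from the allyl group to give the quaternary ester F4.
- Ozonolysis with NaBH4 work-up is followed by spontaneous ring closure to the cis-fused lactone F5.
- LiAlH4 gives the diol F6.
- TBSCl silylates only the unhindered arm hydroxyl to give the neopentyl alcohol F7.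
- Dess–Martin oxidation delivers 13.

Step 20. Facial selection in thiiranium formation may be poor on this dialkyl-substituted alkene, or the sulfenyl transfer may be disturbed by the free hydroxyl groups. The fallback sets out from 29 and returns at 33, and it replaces sulfur by oxygen transfer.
- TBSOTf and 2,6-lutidine give the tetrasilyl ether F8.
- Shi epoxidation with the L-fructose-derived ketone and KHSO5 gives the (S,S)-epoxide F9.
- KHF2 in MeOH frees only the phenol to give the epoxy phenol F10.
- A trace of camphorsulfonic acid in CH2Cl2 makes the phenol open the epoxide at tertiary C2 with inversion (6-endo) to give the (2R,3S)-chroman-3-ol F11.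
- Martin sulfurane dehydrates toward the benzylic C4 hydrogen to give the silylated chromene F12.
- Bu4NF gives 33.

Step 6. Oxygen delivery may be slow or poorly face-selective, because the directing hydroxyl sits three carbons from the alkene. The fallback sets out from 10 and returns at 11, and it fixes the face through a covalent tether.
- TEMPO and PhI(OAc)2 in aqueous MeCN give the carboxylic acid F13.
- I2 and NaHCO3 effect iodolactonisation. The carboxylate can attack the tertiary carbon only from the arm face, with iodine anti, and this gives the iodolactone F14.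
- K2CO3 in MeOH opens the lactone, and the released tertiary alkoxide displaces the neighbouring iodide to give the cis epoxy ester F15.
- LiBH4 reduces the ester to 11.

Further compounds
F1 | step 8 | (6S)-6-allyl-6-methyl-2-(trifluoroacetyl)cyclohexanone | C=CC[C@]1(C)CCCC(C(=O)C(F)(F)F)C1=O
F2 | step 8 | (S)-2-allyl-6-diazo-2-methylcyclohexanone | C=CC[C@]1(C)CCCC(=[N+]=[N-])C1=O
F3 | step 8 | methyl (2S)-2-allyl-2-methylcyclopentane-1-carboxylate (C1 epimers) | C=CC[C@]1(C)CCCC1C(=O)OC
F4 | step 8 | methyl (1S,2S)-2-allyl-1,2-dimethylcyclopentane-1-carboxylate | C=CC[C@]1(C)CCC[C@]1(C)C(=O)OC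
F5 | step 8 | cis-fused six-membered lactone of the hydroxyethyl acid (both ring-fusion carbons methylated) | O=C1OCC[C@]2(C)CCC[C@]12C
F6 | step 8 | 2-[(1S,2S)-2-(hydroxymethyl)-1,2-dimethylcyclopentyl]ethanol | OCC[C@]1(C)CCC[C@]1(C)CO
F7 | step 8 | {(1S,2S)-2-[2-(tert-butyldimethylsilyloxy)ethyl]-1,2-dimethylcyclopentyl}methanol | CC(C)(C)[Si](C)(C)OCC[C@]1(C)CCC[C@]1(C)CO
F8 | step 20 | tetrakis(tert-butyldimethylsilyl) ether from 29 | COc1cc(C)c(O[Si](C)(C)C(C)(C)C)c(C/C=C(\C)CC(O[Si](C)(C)C(C)(C)C)C[C@]2(C)CCC[C@]2(C)C(O[Si](C)(C)C(C)(C)C)C#CC(C)(C)O[Si](C)(C)C(C)(C)C)c1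
F9 | step 20 | (S,S)-epoxide of F8 | COc1cc(C)c(O[Si](C)(C)C(C)(C)C)c(C[C@@H]2O[C@@]2(C)CC(O[Si](C)(C)C(C)(C)C)C[C@]2(C)CCC[C@]2(C)C(O[Si](C)(C)C(C)(C)C)C#CC(C)(C)O[Si](C)(C)C(C)(C)C)c1
F10 | step 20 | epoxy phenol from F9 | COc1cc(C)c(O)c(C[C@@H]2O[C@@]2(C)CC(O[Si](C)(C)C(C)(C)C)C[C@]2(C)CCC[C@]2(C)C(O[Si](C)(C)C(C)(C)C)C#CC(C)(C)O[Si](C)(C)C(C)(C)C)c1
F11 | step 20 | (2R,3S)-chroman-3-ol, three alkyl silyl ethers retained | COc1cc(C)c2c(c1)C[C@H](O)[C@@](C)(CC(O[Si](C)(C)C(C)(C)C)C[C@]1(C)CCC[C@]1(C)C(O[Si](C)(C)C(C)(C)C)C#CC(C)(C)O[Si](C)(C)C(C)(C)C)O2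
F12 | step 20 | (2R)-2H-chromene, three alkyl silyl ethers retained | COc1cc(C)c2c(c1)C=C[C@@](C)(CC(O[Si](C)(C)C(C)(C)C)C[C@]1(C)CCC[C@]1(C)C(O[Si](C)(C)C(C)(C)C)C#CC(C)(C)O[Si](C)(C)C(C)(C)C)O2
F13 | step 6 | [(1S)-1,2-dimethylcyclohex-2-en-1-yl]acetic acid | OC(=O)C[C@]1(C)CCCC=C1C
F14 | step 6 | cis-fused iodolactone, lactone oxygen on the arm face, iodine on the opposite face | O=C1C[C@]2(C)CCC[C@@H](I)[C@]2(C)O1
F15 | step 6 | methyl [(1R,2S,6S)-1,2-dimethyl-7-oxabicyclo[4.1.0]heptan-2-yl]acetate | COC(=O)C[C@]1(C)CCC[C@@H]2O[C@]12C
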